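**Strategy.** The oxolane (O1, C2H2, C3 bearing the carbinol arm, C4 bearing CH3, C5 bearing the aryl group) is disconnected at C3–C4. Titanocene(III) opens a terminal oxirane to a secondary C3 radical, an electrophilic oxirane carbon turned nucleophilic, which closes 5-exo onto the vinyl group of an acyclic (S)-1-arylallyl glycidyl ether. In one operation the ring forms, the vinyl terminus becomes the C4 methyl, the oxirane oxygen becomes the exocyclic CH2OH, and the lone C5 stereocentre relays 4,5-trans and 3,4-cis. The oxirane stereocentre is erased, so racemic glycidol suffices. Ir-catalysed asymmetric allylic etherification builds the precursor; one-pot oxidation and chelation-controlled aryl Grignard addition finish.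

Key step: step 3

Assumption: the (Sa,Sc,Sc)-phosphoramidite is taken to give the (S)-branched ether in step 2 (recalled sense: (Ra,Rc,Rc) gives (R) products from cinnamyl carbonates with N- and O-nucleophiles); if the sense proves opposite, the enantiomeric ligand is used.

**Step 1**
Reactants: 1 (E)-3-(3,4-dimethoxyphenyl)prop-2-en-1-ol
Product: 2 tert-butyl (E)-3-(3,4-dimethoxyphenyl)prop-2-en-1-yl carbonate
Conditions: Boc2O, Bu4NHSO4 (cat.), 30% aq NaOH, CH2Cl2, 0 °C
Reagents that add atoms: di-tert-butyl dicarbonate CC(C)(C)OC(=O)OC(=O)OC(C)(C)C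
Why: O-acylation of a primary allylic alcohol under phase-transfer conditions should give the tert-butyl carbonate needed as leaving group for iridium-catalysed allylic substitution; no stereocentre is formed.

**Step 2**
Reactants: 2 tert-butyl (E)-3-(3,4-dimethoxyphenyl)prop-2-en-1-yl carbonate; 3 rac-oxiran-2-ylmethanol (glycidol)
Product: 4 2-({[(1S)-1-(3,4-dimethoxyphenyl)prop-2-en-1-yl]oxy}methyl)oxirane (both epimers at the oxirane carbon)
Conditions: 3, n-BuLi, THF, −78 °C, then CuI, 0 °C; then 2, [Ir(cod)Cl]2 (2 mol %), (Sa,Sc,Sc)-O,O′-(1,1′-binaphthyl-2,2′-diyl)-N,N-bis(1-phenylethyl)phosphoramidite (4 mol %), THF, rt; aq NH4Cl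
Reagents that add atoms: none
Why: Iridium-catalysed asymmetric allylic etherification with a copper(I) alkoxide (Hartwig type): the cyclometalated Ir–phosphoramidite ionises the carbonate and the alkoxide should attack the aryl-substituted allyl terminus, so the branched ether forms with its (S) centre (the later oxolane C5) set by the ligand, while the oxirane centre stays mixed because it is erased in step 3.

**Step 3**
Reactants: 4 2-({[(1S)-1-(3,4-dimethoxyphenyl)prop-2-en-1-yl]oxy}methyl)oxirane
Product: 5 [(3S,4S,5S)-5-(3,4-dimethoxyphenyl)-4-methyloxolan-3-yl]methanol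
Conditions: Cp2TiCl2 (2.5 equiv), Zn dust, THF, rt, the green Cp2TiCl solution added slowly to 4 in THF; then 0.5 M HCl, 0 °C
Reagents that add atoms: none
Why: Cp2TiCl binds the oxirane oxygen and cleaves the C–O bond to the more substituted carbon by single-electron transfer, so both epimers of 4 converge on one planar secondary β-titanoxy radical (the future C3), which adds to the internal carbon of the vinyl group; the primary radical so formed is captured by a second Cp2TiCl and the C–Ti bond is protonated on work-up to the C4 methyl group. The closest known reaction type is the Nugent–RajanBabu titanocene(III) epoxide–olefin reductive radical cyclization, which is established for 3-oxahex-5-enyl radicals of this kind. The oxolane closes in the 5-exo-trig mode (C3–C4 bond), which the short C–O bonds of the 3-oxa chain favour over 6-endo. Both new stereocentres are set under control of the existing C5 centre in a Beckwith–Houk chair-like transition state: the aryl group on the allylic carbon lies pseudo-equatorial, which should place the developing C4 methyl trans to it, and the CH2OTi group on the radical carbon should end cis to that methyl (1-substituted hexenyl rule), i.e. 4,5-trans/3,4-cis. The step needs regioselective oxirane opening, secured by the terminal oxirane (secondary over primary radical), and ring closure faster than reduction of the radical by Ti(III), secured by keeping Cp2TiCl dilute through slow addition. Minor diastereomers should be separable by chromatography at this stage.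

**Step 4**
Reactants: 5 [(3S,4S,5S)-5-(3,4-dimethoxyphenyl)-4-methyloxolan-3-yl]methanol; 6 3,4-dimethoxyphenylmagnesium bromide
Product: 8 (R)-(3,4-dimethoxyphenyl)[(3R,4S,5S)-5-(3,4-dimethoxyphenyl)-4-methyloxolan-3-yl]methanol, via oxolane-3-carbaldehyde 7 (not isolated)
Conditions: (COCl)2, DMSO, CH2Cl2, −78 °C; i-Pr2NEt, −78 °C; then 6 (5 equiv, THF; the excess also consumes the ammonium salt), −78 → −40 °C; sat. aq NH4Cl
Reagents that add atoms: none
Why: One-pot Swern oxidation/Grignard addition (Ireland–Norbeck protocol) keeps the epimerizable cis-aldehyde 7 cold and unisolated, and both the magnesium chelate between the aldehyde oxygen and ring O1 and the Felkin–Anh arrangement (C4 branch as the large group) expose the carbonyl face opposite to C4 and its cis methyl, so aryl addition should give the (R)-carbinol.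

**Compound list**
1 | (E)-3-(3,4-dimethoxyphenyl)prop-2-en-1-ol (3,4-dimethoxycinnamyl alcohol) | COc1ccc(/C=C/CO)cc1OC | starting material
2 | tert-butyl (E)-3-(3,4-dimethoxyphenyl)prop-2-en-1-yl carbonate | COc1ccc(/C=C/COC(=O)OC(C)(C)C)cc1OC | intermediate
3 | rac-oxiran-2-ylmethanol (glycidol) | OCC1CO1 | starting material
4 | 2-({[(1S)-1-(3,4-dimethoxyphenyl)prop-2-en-1-yl]oxy}methyl)oxirane, both epimers at the oxirane carbon | COc1ccc([C@H](C=C)OCC2CO2)cc1OC | intermediate
5 | [(3S,4S,5S)-5-(3,4-dimethoxyphenyl)-4-methyloxolan-3-yl]methanol (aryl/methyl trans, methyl/CH2OH cis) | COc1ccc([C@H]2OC[C@H](CO)[C@@H]2C)cc1OC | intermediate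
6 | 3,4-dimethoxyphenylmagnesium bromide (commercial THF solution) | COc1ccc([Mg]Br)cc1OC | starting material
7 | (3R,4S,5S)-5-(3,4-dimethoxyphenyl)-4-methyloxolane-3-carbaldehyde | COc1ccc([C@H]2OC[C@H](C=O)[C@@H]2C)cc1OC | intermediate (not isolated)
8 | (R)-(3,4-dimethoxyphenyl)[(3R,4S,5S)-5-(3,4-dimethoxyphenyl)-4-methyloxolan-3-yl]methanol | COc1ccc([C@H]2OC[C@H]([C@@H](O)c3ccc(OC)c(OC)c3)[C@@H]2C)cc1OC | target

**Step count.** Total: 4 steps. Longest linear sequence: 4 steps (1 → 2 → 4 → 5 → 8).

**Steps most likely to fail**

Step 2. The oxirane-bearing copper alkoxide may oligomerize or be ring-opened before it is allylated, or the electron-rich allyl–iridium intermediate may leak to the linear ether or lose enantioselectivity. The fallback sets out from 6 and returns at 4, replacing catalytic asymmetric etherification by enzymatic resolution and a Williamson reaction. Compound 6 is added to acrolein (THF, −78 °C) to give rac-1-(3,4-dimethoxyphenyl)prop-2-en-1-ol F1. A lipase (CAL-B, vinyl acetate, MTBE) should acylate the (R)-enantiomer to (R)-1-(3,4-dimethoxyphenyl)prop-2-en-1-yl acetate F3 and leave (S)-1-(3,4-dimethoxyphenyl)prop-2-en-1-ol F2 (Kazlauskas rule, aryl as the large group). F2 is then O-alkylated with racemic epichlorohydrin (NaH, Bu4NI cat., DMF) to give 4.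

Step 3. The β-titanoxy radical may be reduced by Ti(III) and lose the oxygen by β-elimination before it cyclizes, or the chair preference may be too weak for useful 3,4-cis selectivity. The fallback sets out from 2 and returns at 5, using a vinyl radical and setting C3 afterwards by hydroboration. Compound 2 is etherified under the step 2 conditions with 2-bromoprop-2-en-1-ol to give 4-[(1S)-1-[(2-bromoprop-2-en-1-yl)oxy]prop-2-en-1-yl]-1,2-dimethoxybenzene F4. Bu3SnH/AIBN (benzene, 80 °C, slow addition) should close the vinyl radical 5-exo to (2S,3S)-2-(3,4-dimethoxyphenyl)-3-methyl-4-methylideneoxolane F5, with aryl and methyl trans. Hydroboration with 9-BBN from the face opposite to the adjacent methyl, then NaOH/H2O2, should give 5.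

Step 4. Facial selectivity in the aryl addition to 7 may be insufficient. The fallback sets out from 7 and returns at 8, setting the carbinol centre by reagent-controlled ketone reduction instead of substrate-controlled addition. The adduct mixture of 8 and its epimer (S)-(3,4-dimethoxyphenyl)[(3R,4S,5S)-5-(3,4-dimethoxyphenyl)-4-methyloxolan-3-yl]methanol F6 is oxidized (Dess–Martin periodinane, NaHCO3, CH2Cl2) to (3,4-dimethoxyphenyl)[(3R,4S,5S)-5-(3,4-dimethoxyphenyl)-4-methyloxolan-3-yl]methanone F7. F7 is reduced with Me-CBS/BH3·SMe2 (catalyst enantiomer chosen for the (R)-carbinol; aryl as the large group), which should give 8. The reagent has to override the substrate bias here, since the same chelate/Felkin argument favours the unwanted epimer on hydride addition.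

**Further compounds**
F1 | step 2 | rac-1-(3,4-dimethoxyphenyl)prop-2-en-1-ol | COc1ccc(C(O)C=C)cc1OC
F2 | step 2 | (S)-1-(3,4-dimethoxyphenyl)prop-2-en-1-ol | COc1ccc([C@H](C=C)O)cc1OC
F3 | step 2 | (R)-1-(3,4-dimethoxyphenyl)prop-2-en-1-yl acetate | COc1ccc([C@@H](C=C)OC(C)=O)cc1OC
F4 | step 3 | 4-[(1S)-1-[(2-bromoprop-2-en-1-yl)oxy]prop-2-en-1-yl]-1,2-dimethoxybenzene | COc1ccc([C@H](C=C)OCC(Br)=C)cc1OC
F5 | step 3 | (2S,3S)-2-(3,4-dimethoxyphenyl)-3-methyl-4-methylideneoxolane | COc1ccc([C@H]2OCC(=C)[C@@H]2C)cc1OC
F6 | step 4 | (S)-(3,4-dimethoxyphenyl)[(3R,4S,5S)-5-(3,4-dimethoxyphenyl)-4-methyloxolan-3-yl]methanol | COc1ccc([C@H]2OC[C@H]([C@H](O)c3ccc(OC)c(OC)c3)[C@@H]2C)cc1OC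
F7 | step 4 | (3,4-dimethoxyphenyl)[(3R,4S,5S)-5-(3,4-dimethoxyphenyl)-4-methyloxolan-3-yl]methanone | COc1ccc([C@H]2OC[C@H](C(=O)c3ccc(OC)c(OC)c3)[C@@H]2C)cc1OC
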